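Linking of G keeps pace with ring closure when D stands at 2.67 times its charge; call this the break-even level. With D at a fraction f of its charge, the link share of each G used (its selectivity) is f / (f + 2.67). You now need the flasks and what is asked.

common to all: time 30 h

| charge | G | D | remark |
|---|---|---|---|
| alder | 0.050 M (fed, over 80 min) | 0.0510 M | all else is in the flask from the start; the feed brings no volume worth counting |
| ash | 0.050 M (fed, over 12 h) | 0.0510 M | all else is in the flask from the start; the feed brings no volume worth counting |
| larch | 0.050 M | 0.0510 M | everything together at the start |
| birch | 0.050 M | 0.0510 M (fed, over 12 h) | all else is in the flask from the start; the feed brings no volume worth counting |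

    G + D → G.D (k1 = 0.11 M⁻¹ min⁻¹)
    G + D → J, rate k2*[G] as long as [D] is above zero (k2 = 0.015 min⁻¹)
    D → Q (k3 = 0.0031 min⁻¹)
    Z ⇌ G.D, rate k4*(cs4 - [G.D]) while solid is left; crystals form when [G.D] > cs4 (cs4 = 27 mM, k4 = 0.27 min⁻¹)
    G + G.D ⇌ G.G.D, settled at all times (K5 = 25 M⁻¹)

- in percentages every species weighs as the G in it: one G.G.D counts as two
- for G.D the Z and G.G.D are counted in
- as a solid, counted per litre of solution: Z
- in an amount of G.D, one G.G.D counts as one G.D
- run time (alder): 30 h

- the flask with the highest amount of G.D, in percent of the G charged ("all alike" if they lie within 1.5 percentage points) (alder / ash / larch / birch / all alike)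
- final G.D, as a percentage of the G charged, in alder
- final G.D, as a percentage of the G charged, in ash
- final G.D, as a percentage of the G charged, in larch
- final G.D, as a percentage of the G charged, in birch

Here is my own bracket for larch, with G.G.D set aside.

1. In larch f starts at one and only falls, so the link share cannot pass 27.2%. That is less than the 54.0% of the G charge that the solubility allows, so I expect no Z.

2. One D goes with each G used, and the charges are nearly equal, so f falls about in step with G. Averaging the share over that fall gives a ceiling of 15.3%, since D lost to Q can only lower f.

3. For the floor, put that answer back in. I estimate that a G lives 66.7 min against rings alone, and that links shorten this to about 56.4 min. Over that time Q takes about 17.5% of the D.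

4. Charge that whole loss at the start, so that D begins at 82.5% of its charge. The same average then gives an estimated floor of 10.8%.

5. The forecast names larch as highest, with 11.3% in alder, 5.8% in ash, 12.3% in larch and 0.2% in birch, on the ground that “the all-at-once flask keeps the most D while G is reacting”. Its larch value lies inside my bracket, above the floor and below the ceiling.

The simulation also puts larch first, with 13.2% there, 11.0% in alder, 5.37% in ash and 0.0643% in birch; the larch value lies inside my bracket, above the floor and below the ceiling. In larch, links, rings and Q formed while D, the limiting reagent, lasted, and at 30.0 h D stood at 0% and free G at 9.83%. In birch, D stood at 4.34% of its charge at 12.0 h, which makes the link share 1.60%. Applied to the 2.88% of G then in birch, that share gives 0.0461% on top of the 0.0383% of G.D there. D in birch then fell to 0.0276% at 30.0 h, and birch ended below that sum, at 0.0643%.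

The rate constants come from no measurement; the flask was simulated.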